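**Plan**

- Numbering: the upper flavan is O1–C8a (benzo ring A, 4-hydroxyphenyl ring B, pyran ring C); the lower unit is primed (ring D = C4a', C5'–C8', C8a'; ring F = O1', C2', C3', C4'; ring E = the pyrogallol ring).
- Retrosynthesis removes the O-protecting groups, then cuts C4'–C4a' (ring F), then the aryl ether O1'–C2', then the interflavan bond C4–C8'. This leads back to (2S)-liquiritigenin, phloroglucinol and 3,4,5-trihydroxybenzaldehyde.
- Forward: ring C comes with liquiritigenin; ring D is attached to C4 as free phloroglucinol; ring E with C2'–C4' is hung on one ring D oxygen; ring F is closed last by arene attack on a terminal epoxide.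
- Enabling feature: before ring F exists, the two ring D oxygens flanking C8' are equivalent, so C-flavanylation of phloroglucinol has no C6'/C8' ambiguity. Once one of them is etherified, C4a' is the only unsubstituted carbon ortho to O1'.
- Stereochemistry: C2 (S) is bought with liquiritigenin; C4 (R) comes from pseudo-axial arene attack trans to the 2-aryl group; C3' (R) from a Sharpless kinetic resolution with L-(+)-DIPT; C2' (R) from Mitsunobu inversion of an (S)-carbinol.

Key step: step 9

Remark: (2S)-liquiritigenin of high enantiomeric purity and 3,4,5-trihydroxybenzaldehyde are taken as purchasable; any residual enantiomer of 10 becomes a diastereomer after step 8 and is expected to be removed by chromatography there.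

**Route**

Step 1
Reactants: 1 (2S)-liquiritigenin
Product: 2 (2S)-7-(benzyloxy)-2-[4-(benzyloxy)phenyl]-2,3-dihydro-4H-chromen-4-one
Conditions: BnOH (2.5 equiv), PPh3, DIAD, THF, 0 °C to rt
Reagents that add atoms: benzyl alcohol, OCc1ccccc1
Why: Mitsunobu O-alkylation of the two phenols runs without free base, so the base-induced flavanone–chalcone ring opening that would racemise C2 should be avoided.

Step 2
Reactants: 2 (2S)-7-(benzyloxy)-2-[4-(benzyloxy)phenyl]-2,3-dihydro-4H-chromen-4-one
Product: 3 (2S,4S)-7-(benzyloxy)-2-[4-(benzyloxy)phenyl]chroman-4-ol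
Conditions: NaBH4, THF–MeOH, 0 °C
Reagents that add atoms: none
Why: Borohydride reduction of the aryl ketone by axial hydride delivery should give mainly the 2,4-cis (4S) alcohol, whose C4 configuration is of no consequence because C4 is ionised in step 3.

Step 3
Reactants: 3 (2S,4S)-7-(benzyloxy)-2-[4-(benzyloxy)phenyl]chroman-4-ol; 4 phloroglucinol
Product: 5 2-[(2S,4R)-7-(benzyloxy)-2-[4-(benzyloxy)phenyl]chroman-4-yl]benzene-1,3,5-triol
Conditions: phloroglucinol (5 equiv), TsOH·H2O (10 mol %), 1,4-dioxane, rt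
Reagents that add atoms: none
Why: Acid-catalysed Friedel–Crafts benzylation through the flavan-4-yl cation (stabilised by O1 and O7) can give only one constitutional isomer with symmetric phloroglucinol, and pseudo-axial attack on the half-chair cation with its equatorial 2-aryl group should set C4 as R (2,4-trans), the isomer that also keeps the 2,6-dioxygenated aryl group clear of the peri C5–H.

Step 4
Reactants: 5 2-[(2S,4R)-7-(benzyloxy)-2-[4-(benzyloxy)phenyl]chroman-4-yl]benzene-1,3,5-triol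
Product: 6 2-[(2S,4R)-7-(benzyloxy)-2-[4-(benzyloxy)phenyl]chroman-4-yl]-5-[(triisopropylsilyl)oxy]benzene-1,3-diol
Conditions: TIPSCl (1.05 equiv), imidazole, DMF, 0 °C
Reagents that add atoms: chlorotriisopropylsilane, CC(C)[Si](Cl)(C(C)C)C(C)C
Why: Silylation with a bulky silyl chloride is governed by steric access, and the C5' hydroxyl is the only one of the three not flanked by the flavan-4-yl group, so mono-silylation there should leave the two equivalent hydroxyls next to C8' free.

Step 5
Reactants: 7 3,4,5-trihydroxybenzaldehyde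
Product: 8 3,4,5-tris(benzyloxy)benzaldehyde
Conditions: BnBr (3.3 equiv), K2CO3, DMF, rt to 50 °C, argon
Reagents that add atoms: benzyl bromide, BrCc1ccccc1
Why: Williamson etherification of the three phenols is routine for gallate-type arenes when air is excluded.

Step 6
Reactants: 8 3,4,5-tris(benzyloxy)benzaldehyde
Product: 9 racemic 1-[3,4,5-tris(benzyloxy)phenyl]prop-2-en-1-ol
Conditions: CH2=CHMgBr, THF, −78 to 0 °C; aqueous NH4Cl
Reagents that add atoms: vinylmagnesium bromide, C=C[Mg]Br
Why: Grignard addition to the aldehyde gives the secondary allylic alcohol as a racemate, which is resolved in step 7.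

Step 7
Reactants: 9 racemic 1-[3,4,5-tris(benzyloxy)phenyl]prop-2-en-1-ol
Product: 10 (S)-[(2R)-oxiran-2-yl][3,4,5-tris(benzyloxy)phenyl]methanol
Conditions: Ti(OiPr)4 (10 mol %), L-(+)-DIPT (15 mol %), t-BuOOH (0.45 equiv), 4 Å molecular sieves, CH2Cl2, −20 °C
Reagents that add atoms: tert-butyl hydroperoxide, CC(C)(C)OO
Why: In the Sharpless kinetic resolution the titanium–L-(+)-tartrate catalyst should epoxidise the (R)-allylic alcohol much faster than its enantiomer and with erythro selectivity, giving the epoxide carbon as R (the future C3') beside an unchanged carbinol whose descriptor becomes S only because the oxiranyl group now outranks the aryl group.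

Step 8
Reactants: 6 2-[(2S,4R)-7-(benzyloxy)-2-[4-(benzyloxy)phenyl]chroman-4-yl]-5-[(triisopropylsilyl)oxy]benzene-1,3-diol; 10 (S)-[(2R)-oxiran-2-yl][3,4,5-tris(benzyloxy)phenyl]methanol
Product: 11 2-[(2S,4R)-7-(benzyloxy)-2-[4-(benzyloxy)phenyl]chroman-4-yl]-3-{(R)-[(2R)-oxiran-2-yl][3,4,5-tris(benzyloxy)phenyl]methoxy}-5-[(triisopropylsilyl)oxy]phenol
Conditions: PPh3, DIAD, toluene, 0 °C to rt (6 in slight excess)
Reagents that add atoms: none
Why: In this Mitsunobu etherification one of the two equivalent phenolic oxygens displaces the oxyphosphonium ion of the secondary carbinol with inversion, which sets C2' as R while the epoxide is untouched, and the remaining flanking hydroxyl is then too hindered to react a second time.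

Step 9
Reactants: 11 2-[(2S,4R)-7-(benzyloxy)-2-[4-(benzyloxy)phenyl]chroman-4-yl]-3-{(R)-[(2R)-oxiran-2-yl][3,4,5-tris(benzyloxy)phenyl]methoxy}-5-[(triisopropylsilyl)oxy]phenol
Product: 12 (2R,3R)-8-[(2S,4R)-7-(benzyloxy)-2-[4-(benzyloxy)phenyl]chroman-4-yl]-5-[(triisopropylsilyl)oxy]-2-[3,4,5-tris(benzyloxy)phenyl]chromane-3,7-diol
Conditions: BF3·OEt2 (0.3 equiv), CH2Cl2, −78 to −20 °C; Et3N quench
Reagents that add atoms: none
Why: BF3 coordinates the epoxide oxygen, and the ring D carbon C4a' (ortho to O1' and O5', para to the free C7' hydroxyl) attacks the terminal epoxide carbon C4' from the rear; proton loss from the arenium ion restores aromaticity and leaves the C3' oxygen as the secondary alcohol. The closest known reaction type is the Lewis-acid-catalysed or hexafluoroisopropanol-promoted intramolecular Friedel–Crafts epoxide–arene cyclisation of aryl glycidyl ethers, including 1-aryl-substituted ones, to chroman-3-ols. Ring F closes in the 6-endo mode (the epoxide C–C bond ends up inside the new ring), because the 5-exo alternative would require attack at the secondary carbon C3' next to the branched C2' and would give a strained dihydrobenzofuran. No stereocentre is created: C3' keeps its C–O bond and C2' is a spectator, so the 2',3'-cis relationship built in steps 7 and 8 is carried into ring F. The step needs site selectivity on ring D and chemoselectivity over acid scission of the C4–C8' bond. The first is secured because C8' is substituted and C6' cannot reach the epoxide; the second by the low temperature, the sub-stoichiometric Lewis acid and the missing 5-oxygen on ring A, which makes the flavan-4-yl cation a poorer leaving group than in 5,7-dioxygenated flavans.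

Step 10
Reactants: 12 (2R,3R)-8-[(2S,4R)-7-(benzyloxy)-2-[4-(benzyloxy)phenyl]chroman-4-yl]-5-[(triisopropylsilyl)oxy]-2-[3,4,5-tris(benzyloxy)phenyl]chromane-3,7-diol
Product: 13 (2R,3R)-8-[(2S,4R)-7-(benzyloxy)-2-[4-(benzyloxy)phenyl]chroman-4-yl]-2-[3,4,5-tris(benzyloxy)phenyl]chromane-3,5,7-triol
Conditions: TBAF (1.1 equiv), AcOH (1.1 equiv), THF, 0 °C, argon
Reagents that add atoms: none
Why: Fluoride cleaves the aryl silyl ether selectively, and the acetic acid buffer keeps the electron-rich phenoxide from oxidising or epimerising anything.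

Step 11
Reactants: 13 (2R,3R)-8-[(2S,4R)-7-(benzyloxy)-2-[4-(benzyloxy)phenyl]chroman-4-yl]-2-[3,4,5-tris(benzyloxy)phenyl]chromane-3,5,7-triol
Product: 14 (2R,3R)-8-[(2S,4R)-7-hydroxy-2-(4-hydroxyphenyl)chroman-4-yl]-2-(3,4,5-trihydroxyphenyl)chromane-3,5,7-triol (target)
Conditions: H2 (1 atm), Pd(OH)2/C, THF–MeOH, rt
Reagents that add atoms: none
Why: Catalytic hydrogenolysis removes the five benzyl ethers under neutral conditions that are routinely used on benzylated oligoflavans without cleaving the C2–O1 or interflavan bonds.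

**Compound list**

1 | (2S)-liquiritigenin | Oc1ccc([C@@H]2CC(=O)c3ccc(O)cc3O2)cc1 | starting material
2 | (2S)-7-(benzyloxy)-2-[4-(benzyloxy)phenyl]-2,3-dihydro-4H-chromen-4-one | c1ccccc1COc1ccc([C@@H]2CC(=O)c3ccc(OCc4ccccc4)cc3O2)cc1 | intermediate
3 | (2S,4S)-7-(benzyloxy)-2-[4-(benzyloxy)phenyl]chroman-4-ol | c1ccccc1COc1ccc([C@@H]2C[C@H](O)c3ccc(OCc4ccccc4)cc3O2)cc1 | intermediate
4 | phloroglucinol | Oc1cc(O)cc(O)c1 | starting material
5 | 2-[(2S,4R)-7-(benzyloxy)-2-[4-(benzyloxy)phenyl]chroman-4-yl]benzene-1,3,5-triol | c1ccccc1COc1ccc([C@@H]2C[C@@H](c5c(O)cc(O)cc5O)c3ccc(OCc4ccccc4)cc3O2)cc1 | intermediate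
6 | 2-[(2S,4R)-7-(benzyloxy)-2-[4-(benzyloxy)phenyl]chroman-4-yl]-5-[(triisopropylsilyl)oxy]benzene-1,3-diol | c1ccccc1COc1ccc([C@@H]2C[C@@H](c5c(O)cc(O[Si](C(C)C)(C(C)C)C(C)C)cc5O)c3ccc(OCc4ccccc4)cc3O2)cc1 | intermediate
7 | 3,4,5-trihydroxybenzaldehyde | O=Cc1cc(O)c(O)c(O)c1 | starting material
8 | 3,4,5-tris(benzyloxy)benzaldehyde | O=Cc1cc(OCc2ccccc2)c(OCc2ccccc2)c(OCc2ccccc2)c1 | intermediate
9 | racemic 1-[3,4,5-tris(benzyloxy)phenyl]prop-2-en-1-ol | C=CC(O)c1cc(OCc2ccccc2)c(OCc2ccccc2)c(OCc2ccccc2)c1 | intermediate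
10 | (S)-[(2R)-oxiran-2-yl][3,4,5-tris(benzyloxy)phenyl]methanol | O[C@@H](c1cc(OCc2ccccc2)c(OCc2ccccc2)c(OCc2ccccc2)c1)[C@H]1CO1 | intermediate
11 | 2-[(2S,4R)-7-(benzyloxy)-2-[4-(benzyloxy)phenyl]chroman-4-yl]-3-{(R)-[(2R)-oxiran-2-yl][3,4,5-tris(benzyloxy)phenyl]methoxy}-5-[(triisopropylsilyl)oxy]phenol | c1ccccc1COc1ccc([C@@H]2C[C@@H](c6c(O)cc(O[Si](C(C)C)(C(C)C)C(C)C)cc6O[C@H](c7cc(OCc8ccccc8)c(OCc8ccccc8)c(OCc8ccccc8)c7)[C@H]7CO7)c3ccc(OCc5ccccc5)cc3O2)cc1 | intermediate
12 | (2R,3R)-8-[(2S,4R)-7-(benzyloxy)-2-[4-(benzyloxy)phenyl]chroman-4-yl]-5-[(triisopropylsilyl)oxy]-2-[3,4,5-tris(benzyloxy)phenyl]chromane-3,7-diol | c1ccccc1COc1ccc([C@@H]2C[C@@H](c6c(O)cc(O[Si](C(C)C)(C(C)C)C(C)C)c7c6O[C@H](c8cc(OCc9ccccc9)c(OCc9ccccc9)c(OCc9ccccc9)c8)[C@H](O)C7)c3ccc(OCc5ccccc5)cc3O2)cc1 | intermediate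
13 | (2R,3R)-8-[(2S,4R)-7-(benzyloxy)-2-[4-(benzyloxy)phenyl]chroman-4-yl]-2-[3,4,5-tris(benzyloxy)phenyl]chromane-3,5,7-triol | c1ccccc1COc1ccc([C@@H]2C[C@@H](c6c(O)cc(O)c7c6O[C@H](c8cc(OCc9ccccc9)c(OCc9ccccc9)c(OCc9ccccc9)c8)[C@H](O)C7)c3ccc(OCc5ccccc5)cc3O2)cc1 | intermediate
14 | (2R,3R)-8-[(2S,4R)-7-hydroxy-2-(4-hydroxyphenyl)chroman-4-yl]-2-(3,4,5-trihydroxyphenyl)chromane-3,5,7-triol | Oc1ccc([C@@H]2C[C@@H](c3c(O)cc(O)c4c3O[C@H](c3cc(O)c(O)c(O)c3)[C@H](O)C4)c3ccc(O)cc3O2)cc1 | target

**Totals and risks**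

Total step count: 11. Longest linear sequence: 8 steps (steps 1, 2, 3, 4, 8, 9, 10, 11, from 1); the epoxy alcohol branch (steps 5–7) joins at step 8.

Steps most likely to fail:

1. Step 9. The activated epoxide may rearrange by hydride shift (Meinwald rearrangement), the electron-rich benzylic C2'–O1' ether may ionise, or the acid may cleave the interflavan bond before the arene attacks C4'. The fallback gives up the late closure of ring F; it sets out from 3 and comes back at 14. Commercial (−)-epigallocatechin would be benzylated on its five phenols (BnBr, K2CO3, DMF) to (2R,3R)-5,7-bis(benzyloxy)-2-[3,4,5-tris(benzyloxy)phenyl]chroman-3-ol F1. Alcohol 3 would then be ionised with BF3·OEt2 in CH2Cl2 at low temperature in the presence of excess F1. Flavan-4-yl cations are known to attack benzylated flavan-3-ols at C8, again pseudo-axially, so this should give (2R,3R)-5,7-bis(benzyloxy)-8-[(2S,4R)-7-(benzyloxy)-2-[4-(benzyloxy)phenyl]chroman-4-yl]-2-[3,4,5-tris(benzyloxy)phenyl]chroman-3-ol F2. Hydrogenolysis over Pd(OH)2/C as in step 11 would then deliver 14.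

2. Step 8. Etherification of the phenol next to the bulky flavan-4-yl group may be slow, so that the oxyphosphonium ion of the electron-rich benzylic carbinol ionises (loss of configuration at C2') or alkylates ring D on carbon. The fallback builds the ether by allylic substitution and adds the C3' oxygen afterwards; it sets out from 6 and 9 (the unreacted enantiomer from step 7 serves equally) and comes back at 11.
   - Acid-catalysed 1,3-transposition of 9 (dilute H2SO4, aqueous dioxane) would give the conjugated (E)-3-[3,4,5-tris(benzyloxy)phenyl]prop-2-en-1-ol F3, and methyl chloroformate with pyridine would convert it into (E)-3-[3,4,5-tris(benzyloxy)phenyl]prop-2-en-1-yl methyl carbonate F4.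
   - Branch-selective enantioselective allylic etherification of the mono-phenoxide of 6 with F4 ([Ir(cod)Cl]2 and a BINOL-derived phosphoramidite ligand of the enantiomeric series that gives the (S)-ether, THF) would give 2-[(2S,4R)-7-(benzyloxy)-2-[4-(benzyloxy)phenyl]chroman-4-yl]-3-{(1S)-1-[3,4,5-tris(benzyloxy)phenyl]prop-2-enyloxy}-5-[(triisopropylsilyl)oxy]phenol F5, with C2' set by the catalyst.
   - Asymmetric dihydroxylation of the terminal alkene (K2OsO2(OH)4, (DHQ)2PHAL, N-methylmorpholine N-oxide, acetone–water; the face-selection mnemonic assigns this ligand to the 3'R diol) would give (2R,3R)-3-{2-[(2S,4R)-7-(benzyloxy)-2-[4-(benzyloxy)phenyl]chroman-4-yl]-3-hydroxy-5-[(triisopropylsilyl)oxy]phenoxy}-3-[3,4,5-tris(benzyloxy)phenyl]propane-1,2-diol F6.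
   - Tin-mediated tosylation of the primary hydroxyl (Bu2SnO cat., TsCl, Et3N) would give the (2R,3R)-primary 4-methylbenzenesulfonate of that diol F7, and K2CO3 in MeOH would close the epoxide with retention at C3' to give 11.

3. Step 4. Silylation may also occur at a hydroxyl flanking the flavan-4-yl group, or twice, so that the para oxygen is not cleanly differentiated from the two equivalent ones. The fallback differentiates the oxygens before the interflavan bond is made; it sets out from 3 and 4 and comes back at 6. Phloroglucinol in excess would be mono-silylated (TIPSCl, imidazole, DMF; unreacted triol is removed with water) to 5-[(triisopropylsilyl)oxy]benzene-1,3-diol F8. Alcohol 3 would then be coupled with F8 under the acid conditions of step 3. The bulky silyloxy group shields both of its ortho carbons, so the flavan-4-yl cation should enter between the two free hydroxyls and give 6 directly.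

**Further compounds**

F1 | step 9 | (2R,3R)-5,7-bis(benzyloxy)-2-[3,4,5-tris(benzyloxy)phenyl]chroman-3-ol | c1c(OCc5ccccc5)cc(OCc5ccccc5)c2c1O[C@H](c3cc(OCc4ccccc4)c(OCc4ccccc4)c(OCc4ccccc4)c3)[C@H](O)C2
F2 | step 9 | (2R,3R)-5,7-bis(benzyloxy)-8-[(2S,4R)-7-(benzyloxy)-2-[4-(benzyloxy)phenyl]chroman-4-yl]-2-[3,4,5-tris(benzyloxy)phenyl]chroman-3-ol | c1ccccc1COc1ccc([C@@H]2C[C@@H](c6c(OCc7ccccc7)cc(OCc7ccccc7)c7c6O[C@H](c8cc(OCc9ccccc9)c(OCc9ccccc9)c(OCc9ccccc9)c8)[C@H](O)C7)c3ccc(OCc5ccccc5)cc3O2)cc1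
F3 | step 8 | (E)-3-[3,4,5-tris(benzyloxy)phenyl]prop-2-en-1-ol | OC/C=C/c1cc(OCc2ccccc2)c(OCc2ccccc2)c(OCc2ccccc2)c1
F4 | step 8 | (E)-3-[3,4,5-tris(benzyloxy)phenyl]prop-2-en-1-yl methyl carbonate | COC(=O)OC/C=C/c1cc(OCc2ccccc2)c(OCc2ccccc2)c(OCc2ccccc2)c1
F5 | step 8 | 2-[(2S,4R)-7-(benzyloxy)-2-[4-(benzyloxy)phenyl]chroman-4-yl]-3-{(1S)-1-[3,4,5-tris(benzyloxy)phenyl]prop-2-enyloxy}-5-[(triisopropylsilyl)oxy]phenol | c1ccccc1COc1ccc([C@@H]2C[C@@H](c6c(O)cc(O[Si](C(C)C)(C(C)C)C(C)C)cc6O[C@H](c7cc(OCc8ccccc8)c(OCc8ccccc8)c(OCc8ccccc8)c7)C=C)c3ccc(OCc5ccccc5)cc3O2)cc1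
F6 | step 8 | (2R,3R)-3-{2-[(2S,4R)-7-(benzyloxy)-2-[4-(benzyloxy)phenyl]chroman-4-yl]-3-hydroxy-5-[(triisopropylsilyl)oxy]phenoxy}-3-[3,4,5-tris(benzyloxy)phenyl]propane-1,2-diol | c1ccccc1COc1ccc([C@@H]2C[C@@H](c6c(O)cc(O[Si](C(C)C)(C(C)C)C(C)C)cc6O[C@H](c7cc(OCc8ccccc8)c(OCc8ccccc8)c(OCc8ccccc8)c7)[C@H](O)CO)c3ccc(OCc5ccccc5)cc3O2)cc1
F7 | step 8 | (2R,3R)-3-{2-[(2S,4R)-7-(benzyloxy)-2-[4-(benzyloxy)phenyl]chroman-4-yl]-3-hydroxy-5-[(triisopropylsilyl)oxy]phenoxy}-2-hydroxy-3-[3,4,5-tris(benzyloxy)phenyl]propyl 4-methylbenzenesulfonate | c1ccccc1COc1ccc([C@@H]2C[C@@H](c6c(O)cc(O[Si](C(C)C)(C(C)C)C(C)C)cc6O[C@H](c7cc(OCc8ccccc8)c(OCc8ccccc8)c(OCc8ccccc8)c7)[C@H](O)COS(=O)(=O)c7ccc(C)cc7)c3ccc(OCc5ccccc5)cc3O2)cc1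
F8 | step 4 | 5-[(triisopropylsilyl)oxy]benzene-1,3-diol | CC(C)[Si](Oc1cc(O)cc(O)c1)(C(C)C)C(C)C
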